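**Strategy.** The target is cut at the C9=C11 styrene bond (aryllithium plus C11 aldehyde, then dehydration) and, inside the decalin, at C9–C10. Ring B is made by a boat-locked Ireland–Claisen ring contraction. The step exploits the fact that C11–C9–C8–C7–C6 of ring B can be carried as a δ-lactone whose carbinol carbon C6 bears the tetrasubstituted C5=C10 alkene of a cyclogeranyl ring A. One [3,3] shift then closes ring B, creates the quaternary C10 and places the C8 and C10 methyl groups syn. The precursor is the cis-(4S,6S)-4-methyl-6-(2,6,6-trimethylcyclohexenyl) δ-lactone. The C9 carboxyl, reduced to CH2OH, then directs hydrogenation to the trans-decalin.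

Key step: step 5

Remark: drimane numbering is used for the terpenoid carbons (C11 on C9, C12 the methyl on C8) and primed numbers for the arene (C1′ bonded to C11); the aryl sulfates would be handled as salts and are drawn as free acids.

Step 1
Reactants: 1 β-cyclocitral; 2 methallylmagnesium chloride
Product: 3 (1S)-3-methyl-1-(2,6,6-trimethylcyclohex-1-en-1-yl)but-3-en-1-ol
Conditions: (−)-Ipc2BOMe ((+)-α-pinene series), 2, Et2O, 0 °C; then 1, −78 °C → rt; NaOH, H2O2
Reagents that add atoms: none
Why: Brown asymmetric methallylboration through a closed chair transition state, in which the isopinocampheyl groups of the (+)-α-pinene-derived borane (the antipode that gives (S)-1-phenylbut-3-en-1-ol from benzaldehyde) send the methallyl group to the Si face of the hindered enal and so set C6 as S.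

Step 2
Reactants: 3 (1S)-3-methyl-1-(2,6,6-trimethylcyclohex-1-en-1-yl)but-3-en-1-ol; 4 acryloyl chloride
Product: 5 (1S)-3-methyl-1-(2,6,6-trimethylcyclohex-1-en-1-yl)but-3-en-1-yl prop-2-enoate
Conditions: Et3N, DMAP (cat.), CH2Cl2, 0 °C
Reagents that add atoms: none
Why: DMAP-catalysed acylation (nucleophilic acyl substitution) of the secondary allylic alcohol by the acid chloride, which does not touch the C6 stereocentre.

Step 3
Reactants: 5 (1S)-3-methyl-1-(2,6,6-trimethylcyclohex-1-en-1-yl)but-3-en-1-yl prop-2-enoate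
Product: 6 (6S)-4-methyl-6-(2,6,6-trimethylcyclohex-1-en-1-yl)-5,6-dihydro-2H-pyran-2-one
Conditions: second-generation Grubbs catalyst RuCl2(=CHPh)(H2IMes)(PCy3) (5 mol%), CH2Cl2, 40 °C
Reagents that add atoms: none
Why: Ring-closing metathesis of the acrylate onto the 1,1-disubstituted methallyl alkene closes the six-membered unsaturated lactone with loss of ethene, while the tetrasubstituted ring alkene is inert to the ruthenium carbene.

Step 4
Reactants: 6 (6S)-4-methyl-6-(2,6,6-trimethylcyclohex-1-en-1-yl)-5,6-dihydro-2H-pyran-2-one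
Product: 7 cis-(4S,6S)-4-methyl-6-(2,6,6-trimethylcyclohex-1-en-1-yl)tetrahydro-2H-pyran-2-one
Conditions: Cu(OAc)2·H2O (cat.), 1,2-bis(diphenylphosphino)benzene (cat.), (HMe2Si)2O, t-BuOH, toluene, rt
Reagents that add atoms: none
Why: Copper hydride conjugate reduction (Stryker type, phosphine-ligated CuH turned over by the silane), in which hydride adds axially to C8 of the half-chair lactone on the face anti to the pseudo-equatorial C6 substituent, so the new C8 centre carries its methyl cis to the cyclohexenyl group (4S) and the copper enolate is protonated by t-BuOH.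

Step 5
Reactants: 7 cis-(4S,6S)-4-methyl-6-(2,6,6-trimethylcyclohex-1-en-1-yl)tetrahydro-2H-pyran-2-one
Product: 10 (1R,2S,8aR)-2,5,5,8a-tetramethyl-1,2,3,5,6,7,8,8a-octahydronaphthalene-1-carboxylic acid (8β-methyldrim-5-en-11-oic acid, carboxyl 9α), via silyl ketene acetal 8 (not isolated), via silyl ester 9 (not isolated)
Conditions: t-BuMe2SiCl, KN(SiMe3)2, THF, −78 °C; toluene, 110 °C; 1 M HCl, THF, rt
Reagents that add atoms: none
Why: In situ O-silylation of the potassium enolate gives the ring-locked ketene acetal 8, whose allyl vinyl ether array C9=C11–O1–C6–C5=C10 undergoes a concerted suprafacial [3,3] shift on heating (C9–C10 forms, C6–O1 breaks) to silyl ester 9, which is hydrolysed to 10. The closest known reaction is the Ireland–Claisen ring contraction of δ-lactone silyl ketene acetals that carry an alkenyl group on the carbinol carbon. Ring B closes by sigmatropic C–C bond formation inside a bicyclo[2.2.2]octane-like array in which the C7–C8 bridge ties C6 to C9, so only the boat is possible and the new C5=C6 alkene is cis within the six-membered carbocycle. C10 is controlled by C6, because only the rotamer about C5–C6 that holds C10 over C9 with the C6–O1 bond parallel to the π system can react, so C9 adds to one alkene face; C8, being cis to that alkenyl group, ends with its methyl syn to the C10 methyl, and C9 is set by suprafacial delivery on the face of the ketene acetal that carries the alkenyl group (9α-carboxyl, trans to the C8 methyl). The step needs the pericyclic path to beat ionisation of the allylic C6–O bond, enolate self-condensation and C-silylation, which the internal silyl quench at −78 °C, a non-polar medium free of Lewis acids and the fixed geometry of the lactone are meant to secure.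

Step 6
Reactants: 10 (1R,2S,8aR)-2,5,5,8a-tetramethyl-1,2,3,5,6,7,8,8a-octahydronaphthalene-1-carboxylic acid
Product: 11 [(1R,2S,8aR)-2,5,5,8a-tetramethyl-1,2,3,5,6,7,8,8a-octahydronaphthalen-1-yl]methanol
Conditions: LiAlH4, THF, 0 °C → reflux
Reagents that add atoms: none
Why: Hydride reduction of the carboxylic acid to the primary alcohol with LiAlH4, which leaves the isolated trisubstituted alkene and all stereocentres untouched.

Step 7
Reactants: 11 [(1R,2S,8aR)-2,5,5,8a-tetramethyl-1,2,3,5,6,7,8,8a-octahydronaphthalen-1-yl]methanol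
Product: 12 [(1R,2S,4aS,8aS)-2,5,5,8a-tetramethyldecahydronaphthalen-1-yl]methanol (trans-decalin, 5α-H)
Conditions: [Ir(cod)(PCy3)(py)]PF6 (5 mol%), H2 (1–50 bar), CH2Cl2, rt
Reagents that add atoms: none
Why: Hydroxyl-directed homogeneous hydrogenation, in which the 9α-hydroxymethyl group binds the cationic iridium centre and delivers H2 to the α-face of the C5=C6 alkene, setting C5 with its hydrogen α (trans ring fusion, anti to the C10 methyl).

Step 8
Reactants: 12 [(1R,2S,4aS,8aS)-2,5,5,8a-tetramethyldecahydronaphthalen-1-yl]methanol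
Product: 13 (1R,2S,4aS,8aS)-2,5,5,8a-tetramethyldecahydronaphthalene-1-carbaldehyde
Conditions: Dess–Martin periodinane, CH2Cl2, rt
Reagents that add atoms: none
Why: Dess–Martin oxidation of the hindered primary alcohol to the aldehyde under neutral conditions; any epimerisation at C9 is without consequence because C9 becomes trigonal in step 12.

Step 9
Reactants: 14 4-bromo-2,5-dimethoxybenzaldehyde
Product: 16 4-bromo-2,5-dimethoxyphenol, via aryl formate 15 (not isolated)
Conditions: mCPBA, CH2Cl2, 0 °C → rt; then K2CO3 (cat.), MeOH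
Reagents that add atoms: 3-chloroperoxybenzoic acid, OOC(=O)c1cccc(Cl)c1
Why: Baeyer–Villiger (Dakin-type) oxidation, in which the electron-rich aryl group migrates in the Criegee intermediate to give the aryl formate, which methanolysis cleaves to the phenol.

Step 10
Reactants: 16 4-bromo-2,5-dimethoxyphenol
Product: 17 [2-(4-bromo-2,5-dimethoxyphenoxy)ethyl]trimethylsilane
Conditions: Me3SiCH2CH2OH, PPh3, DIAD, THF, 0 °C → rt
Reagents that add atoms: 2-(trimethylsilyl)ethanol, C[Si](C)(C)CCO
Why: Mitsunobu etherification (SN2 displacement of the primary alkoxyphosphonium by the phenol) installs a fluoride-labile alkyl ether that tolerates organolithiums, mild acid and oxidants.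

Step 11
Reactants: 17 [2-(4-bromo-2,5-dimethoxyphenoxy)ethyl]trimethylsilane; 13 (1R,2S,4aS,8aS)-2,5,5,8a-tetramethyldecahydronaphthalene-1-carbaldehyde
Product: 19 [2,5-dimethoxy-4-(2-trimethylsilylethoxy)phenyl][(1R,2S,4aS,8aS)-2,5,5,8a-tetramethyldecahydronaphthalen-1-yl]methanol (mixture of C11 epimers), via aryllithium 18 (not isolated)
Conditions: n-BuLi, THF, −78 °C; then 13, −78 → 0 °C; H2O
Reagents that add atoms: none
Why: Bromine–lithium exchange (much faster than ortho-deprotonation at −78 °C) followed by 1,2-addition of the aryllithium to the aldehyde; the new carbinol centre C11 forms as a mixture, which does not matter because it is removed in the next step.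

Step 12
Reactants: 19 [2,5-dimethoxy-4-(2-trimethylsilylethoxy)phenyl][(1R,2S,4aS,8aS)-2,5,5,8a-tetramethyldecahydronaphthalen-1-yl]methanol
Product: 20 trimethyl[2-(2,5-dimethoxy-4-{(E)-[(2S,4aS,8aS)-2,5,5,8a-tetramethyloctahydronaphthalen-1(2H)-ylidene]methyl}phenoxy)ethyl]silane
Conditions: PPTS (cat.), toluene, 80 °C
Reagents that add atoms: none
Why: Acid-catalysed E1 dehydration through the benzylic cation stabilised by the C2′ and C4′ oxygens, with loss of H9; the E geometry (aryl anti to the quaternary C10, syn to C8) is favoured because the other isomer forces the arene against the C10 methyl and C1.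

Step 13
Reactants: 20 trimethyl[2-(2,5-dimethoxy-4-{(E)-[(2S,4aS,8aS)-2,5,5,8a-tetramethyloctahydronaphthalen-1(2H)-ylidene]methyl}phenoxy)ethyl]silane
Product: 22 C3′-carbaldehyde of 20 (CHO between the C2′ methoxy group and the C4′ silylethyl ether), via C3′-lithio arene 21 (not isolated)
Conditions: n-BuLi, TMEDA, THF, 0 °C; DMF, −78 °C → rt; H2O
Reagents that add atoms: N,N-dimethylformamide, CN(C)C=O
Why: Directed ortho-metalation at C3′, the only ring position flanked by two alkoxy groups, followed by formylation of the aryllithium with DMF.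

Step 14
Reactants: 22 C3′-carbaldehyde of 20
Product: 24 2′,5′-dihydroxy analogue of 22 (hydroquinone with C3′ formyl and C4′ silylethyl ether), via formylquinone 23 (not isolated)
Conditions: (NH4)2Ce(NO3)6, MeCN–H2O, 0 °C; then Na2S2O4, H2O–EtOAc, rt
Reagents that add atoms: water, O
Why: Oxidative demethylation with ceric ammonium nitrate (one-electron oxidation of the para-dimethoxy arene, addition of water, loss of two molecules of methanol) gives the quinone at C2′/C5′, the only para-dioxygenated pair, while the C4′ alkyl ether stays as a vinylogous ester, and dithionite reduces the quinone at once to the hydroquinone.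

Step 15
Reactants: 24 2′,5′-dihydroxy-3′-formyl-4′-(2-trimethylsilylethoxy) arene
Product: 25 2′,5′-bis(hydrogen sulfate) of 24 (handled as its bis-pyridinium salt)
Conditions: SO3·pyridine, pyridine, 50 °C
Reagents that add atoms: sulfur trioxide–pyridine complex, O=S(=O)([O-])[n+]1ccccc1
Why: O-Sulfation of both free phenols by the sulfur trioxide–pyridine complex under basic conditions; the C4′ oxygen is blocked, so only C2′ and C5′ are sulfated.

Step 16
Reactants: 25 2′,5′-bis(hydrogen sulfate) with C4′ silylethyl ether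
Product: 26 CNP0309628.1
Conditions: Bu4NF, DMF, 40 °C; then cold 0.1 M HCl (brief), C18 desalting
Reagents that add atoms: none
Why: Fluoride-induced fragmentation of the 2-(trimethylsilyl)ethyl ether (attack at silicon, β-elimination of ethene and the phenoxide) frees the C4′ phenol under non-acidic conditions that aryl sulfate monoesters tolerate.

**Compound list**

1 | β-cyclocitral (2,6,6-trimethylcyclohex-1-ene-1-carbaldehyde) | CC1=C(C=O)C(C)(C)CCC1 | starting material
2 | methallylmagnesium chloride (2-methylprop-2-enylmagnesium chloride) | CC(=C)C[Mg]Cl | starting material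
3 | (1S)-3-methyl-1-(2,6,6-trimethylcyclohex-1-en-1-yl)but-3-en-1-ol | CC(=C)C[C@H](O)C1=C(C)CCCC1(C)C | intermediate
4 | acryloyl chloride | C=CC(=O)Cl | starting material
5 | (1S)-3-methyl-1-(2,6,6-trimethylcyclohex-1-en-1-yl)but-3-en-1-yl prop-2-enoate | CC(=C)C[C@H](OC(=O)C=C)C1=C(C)CCCC1(C)C | intermediate
6 | (6S)-4-methyl-6-(2,6,6-trimethylcyclohex-1-en-1-yl)-5,6-dihydro-2H-pyran-2-one | O=C1C=C(C)C[C@H](O1)C1=C(C)CCCC1(C)C | intermediate
7 | cis-(4S,6S)-4-methyl-6-(2,6,6-trimethylcyclohex-1-en-1-yl)tetrahydro-2H-pyran-2-one | O=C1C[C@@H](C)C[C@H](O1)C1=C(C)CCCC1(C)C | intermediate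
8 | (2S,4S)-6-(tert-butyldimethylsilyloxy)-4-methyl-2-(2,6,6-trimethylcyclohex-1-en-1-yl)-3,4-dihydro-2H-pyran | CC(C)(C)[Si](C)(C)OC1=C[C@@H](C)C[C@H](O1)C1=C(C)CCCC1(C)C | intermediate (not isolated)
9 | tert-butyldimethylsilyl (1R,2S,8aR)-2,5,5,8a-tetramethyl-1,2,3,5,6,7,8,8a-octahydronaphthalene-1-carboxylate | C[C@H]1CC=C2C(C)(C)CCC[C@]2(C)[C@@H]1C(=O)O[Si](C)(C)C(C)(C)C | intermediate (not isolated)
10 | (1R,2S,8aR)-2,5,5,8a-tetramethyl-1,2,3,5,6,7,8,8a-octahydronaphthalene-1-carboxylic acid (8β-methyldrim-5-en-11-oic acid, 9α-carboxyl) | C[C@H]1CC=C2C(C)(C)CCC[C@]2(C)[C@@H]1C(=O)O | intermediate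
11 | [(1R,2S,8aR)-2,5,5,8a-tetramethyl-1,2,3,5,6,7,8,8a-octahydronaphthalen-1-yl]methanol | C[C@H]1CC=C2C(C)(C)CCC[C@]2(C)[C@@H]1CO | intermediate
12 | [(1R,2S,4aS,8aS)-2,5,5,8a-tetramethyldecahydronaphthalen-1-yl]methanol | C[C@H]1CC[C@H]2C(C)(C)CCC[C@]2(C)[C@@H]1CO | intermediate
13 | (1R,2S,4aS,8aS)-2,5,5,8a-tetramethyldecahydronaphthalene-1-carbaldehyde | C[C@H]1CC[C@H]2C(C)(C)CCC[C@]2(C)[C@@H]1C=O | intermediate
14 | 4-bromo-2,5-dimethoxybenzaldehyde | COc1cc(Br)c(OC)cc1C=O | starting material
15 | 4-bromo-2,5-dimethoxyphenyl formate | COc1cc(Br)c(OC)cc1OC=O | intermediate (not isolated)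
16 | 4-bromo-2,5-dimethoxyphenol | COc1cc(Br)c(OC)cc1O | intermediate
17 | [2-(4-bromo-2,5-dimethoxyphenoxy)ethyl]trimethylsilane | COc1cc(Br)c(OC)cc1OCC[Si](C)(C)C | intermediate
18 | [2,5-dimethoxy-4-(2-trimethylsilylethoxy)phenyl]lithium | [Li]c1cc(OC)c(OCC[Si](C)(C)C)cc1OC | intermediate (not isolated)
19 | [2,5-dimethoxy-4-(2-trimethylsilylethoxy)phenyl][(1R,2S,4aS,8aS)-2,5,5,8a-tetramethyldecahydronaphthalen-1-yl]methanol, C11 epimers | C[C@H]1CC[C@H]2C(C)(C)CCC[C@]2(C)[C@@H]1C(O)c1cc(OC)c(OCC[Si](C)(C)C)cc1OC | intermediate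
20 | trimethyl[2-(2,5-dimethoxy-4-{(E)-[(2S,4aS,8aS)-2,5,5,8a-tetramethyloctahydronaphthalen-1(2H)-ylidene]methyl}phenoxy)ethyl]silane | C[C@H]1CC[C@H]2C(C)(C)CCC[C@]2(C)/C1=C/c1cc(OC)c(OCC[Si](C)(C)C)cc1OC | intermediate
21 | C3′-lithio derivative of 20 | C[C@H]1CC[C@H]2C(C)(C)CCC[C@]2(C)/C1=C/c1cc(OC)c(OCC[Si](C)(C)C)c([Li])c1OC | intermediate (not isolated)
22 | 2,5-dimethoxy-3-{(E)-[(2S,4aS,8aS)-2,5,5,8a-tetramethyloctahydronaphthalen-1(2H)-ylidene]methyl}-6-(2-trimethylsilylethoxy)benzaldehyde | C[C@H]1CC[C@H]2C(C)(C)CCC[C@]2(C)/C1=C/c1cc(OC)c(OCC[Si](C)(C)C)c(C=O)c1OC | intermediate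
23 | 2′,5′-quinone of 22 (C3′ formyl, C4′ silylethyl ether) | C[C@H]1CC[C@H]2C(C)(C)CCC[C@]2(C)/C1=C/C1=CC(=O)C(OCC[Si](C)(C)C)=C(C=O)C1=O | intermediate (not isolated)
24 | 2,5-dihydroxy-3-{(E)-[(2S,4aS,8aS)-2,5,5,8a-tetramethyloctahydronaphthalen-1(2H)-ylidene]methyl}-6-(2-trimethylsilylethoxy)benzaldehyde | C[C@H]1CC[C@H]2C(C)(C)CCC[C@]2(C)/C1=C/c1cc(O)c(OCC[Si](C)(C)C)c(C=O)c1O | intermediate
25 | 2′,5′-bis(hydrogen sulfate) of 24, drawn as the free acid | C[C@H]1CC[C@H]2C(C)(C)CCC[C@]2(C)/C1=C/c1cc(OS(=O)(=O)O)c(OCC[Si](C)(C)C)c(C=O)c1OS(=O)(=O)O | intermediate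
26 | CNP0309628.1: 3′-formyl-4′-hydroxy-2′,5′-bis(sulfooxy)phenyl (E)-alkene on the 8β-methyl trans-drimane, drawn as the free acid | C[C@H]1CC[C@H]2C(C)(C)CCC[C@]2(C)/C1=C/c1cc(OS(=O)(=O)O)c(O)c(C=O)c1OS(=O)(=O)O | target

**Total step count:** 16. **Longest linear sequence:** 14 steps (steps 1–8, then 11–16).

**Steps most likely to fail**

Step 5. The crowded boat, in which C12 is pressed against the C10 methyl while a bond is made to a fully substituted alkene carbon, may be reached too slowly. Ketene acetal 8 could then ionise at the allylic C6–O1 bond and eliminate to an open-chain trienoic acid, or the enolate could condense with unreacted lactone before it is silylated. The fallback takes the C8 stereocentre out of the rearrangement and sets out from alcohol 3. Alkoxide-directed double deprotonation (n-BuLi, TMEDA) metalates the methallyl CH3, and CO2 gives (5S)-5-hydroxy-3-methylidene-5-(2,6,6-trimethylcyclohex-1-en-1-yl)pentanoic acid F1, which is lactonised (cat. TsOH) to the 4-methylidene lactone F2. The same silylation and heating, now with a trigonal C8 and hence without the C12/C10-methyl contact, should pass through ketene acetal F3 and silyl ester F4 to the 8(12)-ene acid F5, in which C10 is still fixed by C6 through the boat. LiAlH4 gives dienol F6. The iridium-catalysed hydrogenation of step 7, directed by the 9α-hydroxymethyl group, should then reduce C8=C12 and C5=C6 from the α-face in one operation (8β-methyl, 5α-H), so the sequence comes back to the route at alcohol 12.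

Step 14. The cerium oxidant may attack the electron-rich C9=C11 alkene that is conjugated to the arene. The formyl-bearing alkoxyquinone 23, activated twice at C4′, may also lose its C4′ ether by addition–elimination of water before it is reduced. The fallback oxidises before it formylates and sets out from styrene 20. (NH4)2Ce(NO3)6 and then Na2S2O4 on the more electron-rich, formyl-free arene give the ordinary alkoxyquinone F7 and the hydroquinone F8. Both phenols are capped (MOMCl, i-Pr2NEt) as the bis(methoxymethyl) ether F9. Ortho-lithiation between the C2′ acetal and the C4′ ether (n-BuLi, TMEDA) and DMF give the aldehyde F10. Finally 2 M HCl in MeOH–THF at room temperature removes both acetals while the 2-(trimethylsilyl)ethyl ether stays, which returns the route to hydroquinone 24.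

Step 7. Hydrogen uptake at the C5=C6 alkene, flanked by the quaternary C4 and C10, may be slow enough for the cationic iridium catalyst to deactivate or to move the alkene. The fallback replaces inner-sphere, hydroxyl-directed delivery by radical hydrogen-atom transfer. Mn(dpm)3 (cat.), PhSiH3 and t-BuOOH in i-PrOH convert alcohol 11 into the tertiary C5 radical, which is quenched to the thermodynamically preferred trans-fused decalin. The sequence sets out from 11 and comes back at 12 without any new compound (F0).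

Further compounds
F1 | step 5 | (5S)-5-hydroxy-3-methylidene-5-(2,6,6-trimethylcyclohex-1-en-1-yl)pentanoic acid | OC(=O)CC(=C)C[C@H](O)C1=C(C)CCCC1(C)C
F2 | step 5 | (6S)-4-methylidene-6-(2,6,6-trimethylcyclohex-1-en-1-yl)tetrahydro-2H-pyran-2-one | O=C1CC(=C)C[C@H](O1)C1=C(C)CCCC1(C)C
F3 | step 5 | (2S)-6-(tert-butyldimethylsilyloxy)-4-methylidene-2-(2,6,6-trimethylcyclohex-1-en-1-yl)-3,4-dihydro-2H-pyran | CC(C)(C)[Si](C)(C)OC1=CC(=C)C[C@H](O1)C1=C(C)CCCC1(C)C
F4 | step 5 | tert-butyldimethylsilyl (1R,8aR)-5,5,8a-trimethyl-2-methylidene-1,2,3,5,6,7,8,8a-octahydronaphthalene-1-carboxylate | C=C1CC=C2C(C)(C)CCC[C@]2(C)[C@@H]1C(=O)O[Si](C)(C)C(C)(C)C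
F5 | step 5 | (1R,8aR)-5,5,8a-trimethyl-2-methylidene-1,2,3,5,6,7,8,8a-octahydronaphthalene-1-carboxylic acid | C=C1CC=C2C(C)(C)CCC[C@]2(C)[C@@H]1C(=O)O
F6 | step 5 | [(1R,8aR)-5,5,8a-trimethyl-2-methylidene-1,2,3,5,6,7,8,8a-octahydronaphthalen-1-yl]methanol | C=C1CC=C2C(C)(C)CCC[C@]2(C)[C@@H]1CO
F7 | step 14 | 2′,5′-quinone of 20 (C4′ silylethyl ether, no formyl group) | C[C@H]1CC[C@H]2C(C)(C)CCC[C@]2(C)/C1=C/C1=CC(=O)C(OCC[Si](C)(C)C)=CC1=O
F8 | step 14 | 2′,5′-hydroquinone from F7 | C[C@H]1CC[C@H]2C(C)(C)CCC[C@]2(C)/C1=C/c1cc(O)c(OCC[Si](C)(C)C)cc1O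
F9 | step 14 | 2′,5′-bis(methoxymethyl) ether of F8 | C[C@H]1CC[C@H]2C(C)(C)CCC[C@]2(C)/C1=C/c1cc(OCOC)c(OCC[Si](C)(C)C)cc1OCOC
F10 | step 14 | C3′-carbaldehyde of F9 | C[C@H]1CC[C@H]2C(C)(C)CCC[C@]2(C)/C1=C/c1cc(OCOC)c(OCC[Si](C)(C)C)c(C=O)c1OCOC
F0 | step 7 | none | none
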